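**Assumption:** the target has no stereocentres, so it is achiral and "single enantiomer" is trivially satisfied. Only the C8 versus C6 regiochemistry on the flavonol matters. The route assumes that C8 of kaempferide is the favoured Mannich and ortho-quinone-methide (o-QM) site.

## Retrosynthetic overview
- The target is a kaempferide (3,5,7-trihydroxy-4'-methoxyflavone) unit joined through a C8–CH2–C3' methylene bridge to a 2',6'-dihydroxy-4'-methoxy-5'-methyl dihydrochalcone. Both ring systems are commercial or quickly made, so no heterocycle needs to be built.
- Disconnect the CH2 bridge as an o-QM coupling. A C8 Mannich base of kaempferide (7-OH/C8-CH2NMe2) is the electrophile. The dihydrochalcone is the nucleophile, and its only free ring carbon is the required site.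
- Make the dihydrochalcone from commercial 2',6'-dihydroxy-4'-methoxyacetophenone by mono-C-methylation, Claisen–Schmidt condensation with 4-hydroxybenzaldehyde, then C=C hydrogenation.
- Ring order: no rings are formed. The flavonol and both aryl rings are preformed, and the only new bond is the C8–CH2–Ar bridge, made last.

## Route

**Step 1**
Reactants: 1 (2',6'-dihydroxy-4'-methoxyacetophenone); 2 (iodomethane)
Product: 3 (1-(2,6-dihydroxy-4-methoxy-3-methylphenyl)ethanone)
Conditions: MeI (1.0 equiv), NaOMe (1.1 equiv), MeOH, 0 °C → rt, 16 h
Reagents that add atoms: MeI, CI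
Why: the mono-phenolate of the symmetric phloroglucinol-type ketone is C-alkylated in protic MeOH (C-methylation via an ambident phenolate, SN2). Because the substrate is symmetric, only one constitutional isomer forms. Limiting MeI minimises the 3,5-dimethyl by-product, and unreacted 1 is recycled.

**Step 2**
Reactants: 3; 4 (4-hydroxybenzaldehyde)
Product: 5 ((E)-1-(2,6-dihydroxy-4-methoxy-3-methylphenyl)-3-(4-hydroxyphenyl)prop-2-en-1-one)
Conditions: 4 (1.2 equiv), 50% aq. KOH, EtOH, rt, 48 h, then HCl workup
Reagents that add atoms: 4-hydroxybenzaldehyde, O=Cc1ccc(O)cc1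
Why: Claisen–Schmidt aldol condensation of the ketone enolate with the aldehyde, followed by dehydration, gives the E-chalcone. No stereocentre is formed.

**Step 3**
Reactants: 5; 6 (hydrogen)
Product: 7 (1-(2,6-dihydroxy-4-methoxy-3-methylphenyl)-3-(4-hydroxyphenyl)propan-1-one)
Conditions: H2 (1 atm), 10% Pd/C, EtOAc/MeOH, rt, 4 h
Reagents that add atoms: none (only H2)
Why: catalytic hydrogenation reduces the conjugated C=C selectively. The chelated aryl ketone and the aryl ethers and phenols are untouched, and no stereocentre results.

**Step 4**
Reactants: 8 (kaempferide); 9 (formaldehyde); 10 (dimethylamine)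
Product: 11 (8-[(dimethylamino)methyl]-3,5,7-trihydroxy-4'-methoxyflavone)
Conditions: 37% aq. HCHO (1.1 equiv), 40% aq. Me2NH (1.1 equiv), EtOH, rt, 12 h
Reagents that add atoms: formaldehyde, C=O; dimethylamine, CNC
Why: Mannich aminomethylation (electrophilic iminium attack) occurs ortho to the acidic 7-OH phenolate, at C8, which is the favoured site in 5,7-dihydroxyflavones. Using about one equivalent of each reagent limits bis-aminomethylation.

**Step 5**
Reactants: 11; 7 (2.0 equiv)
Product: 12 (target, 4'''-hydroxytrianguletin)
Conditions: 1,4-dioxane, 110 °C, sealed tube, 16 h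
Reagents that add atoms: none
Why: thermal loss of Me2NH from 11 gives the 7-oxo-8-methylene o-QM. The very electron-rich ring of 7 (ortho to OH and OMe, para to OH) adds to it in a Michael-type reaction. That ring's only free carbon is the required position, so the bridge forms with defined regiochemistry on the dihydrochalcone side. Excess 7 suppresses kaempferide self-condensation, and no stereocentre forms.

## Compound list
1 | 2',6'-dihydroxy-4'-methoxyacetophenone | COc1cc(O)c(C(C)=O)c(O)c1 | starting material
2 | iodomethane | CI | starting material
3 | 1-(2,6-dihydroxy-4-methoxy-3-methylphenyl)ethanone | Cc1c(OC)cc(O)c(C(C)=O)c1O | intermediate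
4 | 4-hydroxybenzaldehyde | O=Cc1ccc(O)cc1 | starting material
5 | (E)-1-(2,6-dihydroxy-4-methoxy-3-methylphenyl)-3-(4-hydroxyphenyl)prop-2-en-1-one | Cc1c(OC)cc(O)c(C(=O)/C=C/c2ccc(O)cc2)c1O | intermediate
6 | hydrogen | [H][H] | reagent (starting material)
7 | 1-(2,6-dihydroxy-4-methoxy-3-methylphenyl)-3-(4-hydroxyphenyl)propan-1-one | Cc1c(OC)cc(O)c(C(=O)CCc2ccc(O)cc2)c1O | intermediate
8 | kaempferide (3,5,7-trihydroxy-4'-methoxyflavone) | COc1ccc(cc1)-c1oc2cc(O)cc(O)c2c(=O)c1O | starting material
9 | formaldehyde | C=O | starting material
10 | dimethylamine | CNC | starting material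
11 | 8-[(dimethylamino)methyl]kaempferide | COc1ccc(cc1)-c1oc2c(CN(C)C)c(O)cc(O)c2c(=O)c1O | intermediate
12 | 4'''-hydroxytrianguletin (no stereocentres) | COc1ccc(-c2oc3c(Cc4c(O)c(C(=O)CCc5ccc(O)cc5)c(O)c(C)c4OC)c(O)cc(O)c3c(=O)c2O)cc1 | target

## Totals
- Total steps: 5.
- Longest linear sequence: 4 steps (1 → 3 → 5 → 7 → 12). The kaempferide branch is 2 steps (8 → 11 → 12).

## Three steps most likely to fail
1. **Step 5 (o-QM coupling).** The C8 versus C6 selectivity of the flavonol may be poor, and the Mannich base may self-condense.
   - Fallback: build the A-ring regiochemistry first. Couple the Mannich base of 7 with symmetric 2',4',6'-trihydroxyacetophenone (4'- and 6'-OH as MOM ethers). Then run a Claisen–Schmidt reaction with 4-methoxybenzaldehyde and an Algar–Flynn–Oyamada oxidation to form the flavonol ring, followed by MOM removal.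
2. **Step 1 (mono-C-methylation).** Yield is statistical, and O-methylation or 3,5-dimethylation competes.
   - Fallback: mono-Mannich aminomethylation of 1 (Me2NH/HCHO), then H2/Pd–C hydrogenolysis of the benzylic C–N bond to give the methyl group.
3. **Step 2 (Claisen–Schmidt on free polyphenols).** Yield is low because the bis-phenolate ketone is a poor enolate precursor.
   - Fallback: protect all phenols of 3 and 4 as MOM ethers (MOMCl, DIPEA), do the aldol, hydrogenate, and remove MOM with HCl/MeOH. Alternatively, acylate a pre-methylated phloroglucinol ether with 3-(4-hydroxyphenyl)propanoic acid under BF3·Et2O, provided the regiochemistry can be controlled.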